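| flask | substrate | reagent | remark | time |
|---|---|---|---|---|
| south | 0.025 M | 0.050 M | run made earlier |  |
| north-east | 0.013 M | 0.050 M | run made earlier |  |
| west | 0.019 M | 0.050 M | run made earlier |  |
| north-west | 0.025 M | 0.025 M | run made earlier |  |
| summer | 0.025 M | 0.0500 M (fed, over 3.0 min) | all else is in the flask from the start; the feed brings no volume worth counting | 4.0 min |
| autumn | 0.025 M (in portions, 2, over 3.0 min) | 0.0500 M | first portion at the start, last at 3.0 min | 4.0 min |
| noon | 0.025 M (fed, over 3.0 min) | 0.0500 M | all else is in the flask from the start; the feed brings no volume worth counting | 4.0 min |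
| spring | 0.025 M | 0.0500 M | everything together at the start | 4.0 min |

- south (time / min: isomer of the product / %, target / %, substrate / %): 0.200: 11.5, 18.6, 71.1; 0.667: 35.5, 11.3, 52.8; 1.00: 48.2, 8.1, 44.8; 1.50: 58.0, 8.4, 35.3; 2.50: 76.2, 4.5, 21.7
- north-east (time / min: isomer of the product / %, target / %, substrate / %): 1.00: 48.8, 12.3, 40.2; 2.00: 71.9, 5.5, 22.7; 3.00: 84.5, 2.7, 13.9; 4.00: 89.5, 1.4, 8.2; 5.00: 95.4, 0, 3.0
- west (time / min: isomer of the product / %, target / %, substrate / %): 1.00: 48.3, 10.9, 43.2; 2.00: 69.2, 4.2, 23.8; 3.00: 84.7, 2.7, 14.7; 4.00: 88.8, 0.3, 9.1; 5.00: 91.1, 2.4, 3.9
- north-west (time / min: isomer of the product / %, target / %, substrate / %): 0.417: 14.2, 9.7, 76.2; 0.667: 20.2, 8.8, 71.5; 1.33: 35.3, 6.1, 61.2; 2.50: 49.1, 2.8, 46.8; 5.00: 68.1, 2.3, 33.1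

(each reading ± 1 percentage point)

- the analysis behind the earlier runs scatters by 1 percentage point, standard deviation
- on the list of suspects stand: substrate + reagent <-> target; substrate + reagent -> isomer of the product

1. the flask with the highest amount of isomer of the product, in percent of the substrate charged ("all alike" if they lie within 1.5 percentage points) (summer / autumn / noon / spring / all alike)
2. final isomer of the product, as a percentage of the substrate charged, in summer
3. final isomer of the product, as a percentage of the substrate charged, in autumn
4. final isomer of the product, as a percentage of the substrate charged, in noon
5. final isomer of the product, as a percentage of the substrate charged, in spring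

South holds the charges of spring, so its last reading can be carried forward by one closed form. Substrate and target together form the remainder that has still to become isomer, and if isomer forms at a rate proportional to that remainder times the reagent, the second-order law integrates to ln(share of reagent left / share of remainder left) = k × (reagent charge − substrate charge) × time. South's 76.2% of isomer at 2.50 min gives 15.3 L mol⁻¹ min⁻¹, the apparent constant k, a reading that carries the scatter and has target's holding folded in.

Putting everything in at the start, the law gives 87.8% for spring. Feeding the reagent turns the law into a plain exponential if the reagent is taken at its charge less half the substrate charge, 0.0375 M, and the ramp counts for half its time, so summer comes to 76.2%. Feeding the substrate instead, each slice decays for the time it has left, and averaging over the slices gives noon 73.1%. Splitting the substrate means applying the law twice: in autumn the first portion yields 0.0107 M of isomer by 3.0 min, and the remaining substrate and reagent then run for the last stretch, which makes 67.1%.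

The forecast names spring, with 86% there, 73% in summer, 71% in noon and 65% in autumn, and holds that “target acts only as a small reversible reservoir”. Its numbers stand lower than these reckonings in each flask, in the same order.

The flasks give 87.4% in spring, 74.6% in summer, 72.3% in noon and 66.4% in autumn, inside each of the forecast's ranges.

    substrate + reagent ⇌ target (K = 5.70 L mol⁻¹, k = 1.15 L mol⁻¹ s⁻¹)
    substrate + reagent → isomer of the product (k = 0.311 L mol⁻¹ s⁻¹)

In spring at 2.00 min, target holds 5.13% beside 27.0% of substrate, so free substrate is 0.840 of the remainder. The carried k gives 69.7% of isomer in spring at that moment, and the flask holds 67.9% there.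

Autumn with 0.10 M of substrate puts in a first portion equal to the reagent charge, where the law becomes remainder = 1/(1 + k × charge × time), and the second portion leaves the reagent as limiting reagent. The reckoning gives 0.0348 M of isomer by 3.0 min and 43.9% at the end; the computed flask gives 43.0%, with 10.5% of the reagent left.

The earlier runs and the new flask are simulated with made-up constants.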